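**Retrosynthetic overview** (polyketide numbering: C1 = carboxyl carbon lost as CO2, C2 = methyl-bearing carbon, C7 = chain-bearing carbon; written from the building blocks upward)
1. The skeleton comes from two bought pieces: tricosanoic acid 1 (C7 plus the docosyl chain, the "starter") and 4-hydroxy-3,6-dimethyl-2H-pyran-2-one 2 (masked C1–C6 triketide whose 3-methyl is the C2 methyl of a methylmalonate-terminated chain).
2. C6–C7 bond by Claisen condensation: acyl imidazole 3 (from 1) plus dilithio dianion 4 (from 2) gives tetraketide lactone 5; hydroxide unmasks the linear tetraketide acid 6.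
3. The only ring built in the route is the carbocycle (no arene is bought): C2→C7 aldol condensation 6 → 7, then loss of C1 as CO2 with aromatisation to resorcinol 8, as in the alkylresorcinol-synthase pathway, in the same flask as line 2.
4. Tailoring in the order oxidation, then methylation: para-oxidation of 8 at C6 gives hydroxyquinone 9; O-methylation of its single OH (on C5) gives target 10.

Assumption: the target has no stereocentre and no stereogenic double bond, so the "single enantiomer" is the achiral compound itself; 1 and 2 are taken as catalogue chemicals.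

**Step 1**
Reactants: 1 tricosanoic acid; 2 4-hydroxy-3,6-dimethyl-2H-pyran-2-one
Product: 8 5-docosyl-4-methylbenzene-1,3-diol, via N-tricosanoylimidazole 3 (not isolated), via pyrone dianion 4 (not isolated), via tetraketide lactone 5 (not isolated), via tetraketide acid 6 (not isolated), via cyclohexenedione acid 7 (not isolated)
Conditions: 1, 1,1'-carbonyldiimidazole (1.05 equiv), THF, 40 °C, 1 h; add to 2 (2.3 equiv) + LiN(iPr)2 (4.8 equiv), THF, −78 → 0 °C; then 3 M aq KOH, MeOH, Ar, 20 → 45 °C, 16 h; then 6 M HCl to pH 1, 60 °C, 1 h
Reagents that add atoms: none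
Why: Proposed new method: the 6-CH2 carbanion of 4 is C-acylated by 3 (Claisen condensation of a pyrone polyanion; one extra equivalent of 4 absorbs the N–H of the imidazole freed on activation) to give 5, hydroxide opens the lactone to the carboxylate of 6, where Claisen ring closure is impossible, so the C2 enolate (flanked by ketone and carboxylate) adds to the C7 ketone and dehydrates (intramolecular aldol condensation) to 7 with C2 quaternary, and acidification gives the β-keto acid, which loses CO2 and tautomerises to the arene; the closest known reactions are the aqueous KOH cyclisation of tetraacetic acid lactone to orsellinic acid and the enzymatic decarboxylative aldol aromatisation of alkylresorcinol synthases, the new elements being the methyl-substituted C2 and the one-flask sequence; no stereocentre survives.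

**Step 2**
Reactants: 8 5-docosyl-4-methylbenzene-1,3-diol
Product: 9 3-docosyl-5-hydroxy-2-methylcyclohexa-2,5-diene-1,4-dione
Conditions: ON(SO3K)2 (Fremy's salt, 2.5 equiv), aq KH2PO4 (pH 6–7), CH2Cl2, methyltrioctylammonium chloride (10 mol %), 0 → 20 °C, 3 h; dilute HCl wash
Reagents that add atoms: dipotassium nitrosodisulfonate, ON(SO3K)2, [K+].[K+].[O]N(S(=O)(=O)[O-])S(=O)(=O)[O-]
Why: Teuber oxidation: the only free position para to a hydroxyl is C6 (para to the OH next to the methyl group), so the second nitroxide couples there and elimination gives the 2-hydroxy-1,4-quinone, as in orcinol → 2-hydroxy-6-methyl-1,4-benzoquinone; ortho attack from the other OH at the same carbon gives the same compound after tautomerisation.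

**Step 3**
Reactants: 9 3-docosyl-5-hydroxy-2-methylcyclohexa-2,5-diene-1,4-dione
Product: 10 3-docosyl-5-methoxy-2-methylcyclohexa-2,5-diene-1,4-dione (the target)
Conditions: MeOH/CH2Cl2 (3:1), H2SO4 (5 mol %), 40 °C, 12 h
Reagents that add atoms: methanol, CO
Why: Acid-catalysed addition–elimination of methanol on the vinylogous acid (Fischer-type etherification of a 2-hydroxy-1,4-quinone, as for lawsone → 2-methoxy-1,4-naphthoquinone); there is only one OH, acid excludes C-alkylation, and the para-quinone ether is the thermodynamic product.

**Compound list**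
1 | tricosanoic acid | CCCCCCCCCCCCCCCCCCCCCCC(=O)O | starting material
2 | 4-hydroxy-3,6-dimethyl-2H-pyran-2-one | CC1=CC(O)=C(C)C(=O)O1 | starting material
3 | 1-(1H-imidazol-1-yl)tricosan-1-one (N-tricosanoylimidazole) | CCCCCCCCCCCCCCCCCCCCCCC(=O)n1ccnc1 | intermediate
4 | dilithium salt of the dianion of 2 (4-oxide, carbanion at the 6-CH2) | [Li+].[Li+].[CH2-]C1=CC([O-])=C(C)C(=O)O1 | intermediate
5 | 4-hydroxy-3-methyl-6-(2-oxotetracosyl)-2H-pyran-2-one | CCCCCCCCCCCCCCCCCCCCCCC(=O)CC1=CC(O)=C(C)C(=O)O1 | intermediate
6 | 2-methyl-3,5,7-trioxononacosanoic acid (racemic; in the flask as its potassium salt) | CCCCCCCCCCCCCCCCCCCCCCC(=O)CC(=O)CC(=O)C(C)C(=O)O | intermediate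
7 | 6-docosyl-1-methyl-2,4-dioxocyclohex-5-ene-1-carboxylic acid (racemic; stereocentre lost on decarboxylation) | CCCCCCCCCCCCCCCCCCCCCCC1=CC(=O)CC(=O)C1(C)C(=O)O | intermediate
8 | 5-docosyl-4-methylbenzene-1,3-diol | CCCCCCCCCCCCCCCCCCCCCCc1cc(O)cc(O)c1C | intermediate
9 | 3-docosyl-5-hydroxy-2-methylcyclohexa-2,5-diene-1,4-dione | CCCCCCCCCCCCCCCCCCCCCCC1=C(C)C(=O)C=C(O)C1=O | intermediate
10 | 3-docosyl-5-methoxy-2-methylcyclohexa-2,5-diene-1,4-dione | CCCCCCCCCCCCCCCCCCCCCCC1=C(C)C(=O)C=C(OC)C1=O | target

**Totals**
Total step count: 3 (each one-flask sequence counted as one step). Longest linear sequence: 3.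

**Steps most likely to fail, in order of risk**

Step 1 is the main risk. The aldol must form a quaternary carbon at C2. It competes with closure of the chain α-carbon onto the C3 ketone, with retro-Claisen cleavage in KOH, and with decarboxylation of uncyclised 6 on acidification (which leads to a 4-pyranone). The fallback sets out from 1 (activated as 3, as above) and comes back at 8; it takes the methyl group out of the ring-forming step. Bought 4-hydroxy-6-methyl-2H-pyran-2-one (triacetic acid lactone) is converted with LiN(iPr)2 into the dilithium salt of its dianion F1. F1 is acylated by 3 to 4-hydroxy-6-(2-oxotetracosyl)-2H-pyran-2-one F2. Aqueous KOH then closes the unsubstituted C2 onto C7 with the carboxyl group retained (the precedented tetraacetic acid lactone → orsellinic acid closure) to give 2-docosyl-4,6-dihydroxybenzoic acid F3. The carboxyl group of F3 is reduced to the ring methyl group with NaAlH2(OCH2CH2OMe)2 in refluxing xylene (reduction to the salicyl alkoxide, elimination to the ortho-quinone methide, second hydride addition), which gives 8.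

Step 2 is the second risk. The concerns are poor phase transfer of the C22 substrate, competing attack at the carbon between the two hydroxyls, and over-oxidation of the hydroxyquinone. The fallback sets out from 8 and comes back at 9. Vilsmeier–Haack formylation (POCl3, DMF, MeCN, 0 → 20 °C; aqueous NaOAc) at C6, the position para to one OH and ortho to the other, as in orcinol → orcylaldehyde, gives 2-docosyl-4,6-dihydroxy-3-methylbenzaldehyde F4. Dakin oxidation (H2O2, NaOH, THF/H2O, Ar) replaces the formyl group by OH and gives 6-docosyl-5-methylbenzene-1,2,4-triol F5. F5 is oxidised by air (or FeCl3) in aqueous THF to 9.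

Step 3 is the lowest risk. The concerns are incomplete conversion at equilibrium and ketal formation with the long-chain substrate. The fallback sets out from 9 and comes back at 10. Reductive methylation (Na2S2O4, then Me2SO4, KOH, Bu4NBr, THF/H2O, Ar; the triol stage is F5 of the preceding fallback and is not isolated) gives 3-docosyl-1,2,5-trimethoxy-4-methylbenzene F6. Oxidative demethylation of the para-dimethoxy pair with (NH4)2Ce(NO3)6 in MeCN/H2O at 0 °C gives 10; the methoxy group on C5 is the one that stays.

**Further compounds**
F1 | step 1 | dilithium salt of the dianion of 4-hydroxy-6-methyl-2H-pyran-2-one (4-oxide, carbanion at the 6-CH2) | [Li+].[Li+].[CH2-]C1=CC([O-])=CC(=O)O1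
F2 | step 1 | 4-hydroxy-6-(2-oxotetracosyl)-2H-pyran-2-one | CCCCCCCCCCCCCCCCCCCCCCC(=O)CC1=CC(O)=CC(=O)O1
F3 | step 1 | 2-docosyl-4,6-dihydroxybenzoic acid | CCCCCCCCCCCCCCCCCCCCCCc1cc(O)cc(O)c1C(=O)O
F4 | step 2 | 2-docosyl-4,6-dihydroxy-3-methylbenzaldehyde | CCCCCCCCCCCCCCCCCCCCCCc1c(C)c(O)cc(O)c1C=O
F5 | step 2 | 6-docosyl-5-methylbenzene-1,2,4-triol | CCCCCCCCCCCCCCCCCCCCCCc1c(C)c(O)cc(O)c1O
F6 | step 3 | 3-docosyl-1,2,5-trimethoxy-4-methylbenzene | CCCCCCCCCCCCCCCCCCCCCCc1c(C)c(OC)cc(OC)c1OC
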